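Put east and north-west on one clock before ranking them. Every amount below is a fraction of the solid substrate charged.

| flask | solid substrate | partner | temperature | remark | time |
|---|---|---|---|---|---|
| oak | 0.40 M | 0.48 M | 15 °C | run made earlier |  |
| alder | 0.40 M | 1.1 M | 28 °C | run made earlier |  |
| elm | 0.20 M | 0.72 M | 15 °C | run made earlier |  |
| east | 0.40 M | 0.720 M | 20 °C |  | 10 min |
| north-west | 0.40 M | 0.720 M | 35 °C |  | 10 min |

| run | time / min | intermediate / % | target / % |
|---|---|---|---|
| oak | 0.833 | 2.0 | 0.1 |
| oak | 2.50 | 12.0 | 3.2 |
| oak | 5.00 | 26.3 | 9.7 |
| oak | 8.00 | 29.6 | 21.2 |
| oak | 10.0 | 29.7 | 28.5 |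
| alder | 0.833 | 9.9 | 2.7 |
| alder | 2.50 | 30.1 | 25.0 |
| alder | 5.00 | 31.7 | 53.6 |
| alder | 8.00 | 27.3 | 56.3 |
| alder | 10.0 | 26.3 | 55.6 |
| elm | 0.833 | 7.2 | 0.4 |
| elm | 2.50 | 30.3 | 5.1 |
| elm | 5.00 | 42.8 | 20.0 |
| elm | 8.00 | 41.0 | 37.0 |
| elm | 10.0 | 36.0 | 44.7 |

(each reading ± 0.5 percentage points)

- released group is meant together with its crystals
- solid, in amounts per volume of the solution: crystals, solid substrate
- reactions considered so far: starting material + partner -> intermediate + released group; intermediate <-> target; intermediate <-> isomer of the product; crystals <-> released group; solid substrate <-> starting material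
- at the start none of the solid substrate is in solution
- what has only dissolved of solid substrate counts as not reacted

- the flask with the highest amount of intermediate, in percent of the solid substrate charged ("all alike" if they lie within 1.5 percentage points) (east / north-west / all alike)
- final intermediate, as a percentage of the solid substrate charged, in east
- final intermediate, as a percentage of the solid substrate charged, in north-west

Two chemists disagree. The forecaster sees east still climbing: “East should reach about 77% total at 10 min, still approaching equilibrium”. The sceptic thinks east has already reached the balance between intermediate and target, and wants a clock for that.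

Alder's last readings put target at 2.11 times intermediate. The forward constant of intermediate to target, read from oak's last interval, is 0.123 min⁻¹ at 15 °C. From alder's early interval it is 0.669 min⁻¹ at 28 °C, a rise of 0.735 powers of ten. A straight line in those powers gives 0.236 min⁻¹ at 20 °C.

Now define the balance half-life: the time in which a gap between intermediate and its balance with target halves, forward and back steps together (a pre-equilibrium clock). For east it is 1.99 min, shorter than the 10 min allowed. So the sceptic puts both flasks near 0.321 of their intermediate-plus-target sum and expects them alike, with east nearer 25 % than the forecast's figure.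

The forecast says east, with 31 % in east and 25 % in north-west.

The simulation gives 27.9 % in east and 28.0 % in north-west, inside the margin of 1.5 percentage points, so the answer is all alike. The forecast's two numbers were close, but its ranking was not.

    starting material + partner → intermediate + released group (k = 0.570 L mol⁻¹ min⁻¹, Ea = 60.0 kJ mol⁻¹)
    intermediate ⇌ target (K = 2.70, k = 0.320 min⁻¹, Ea = 94.0 kJ mol⁻¹, ΔH = −29.0 kJ mol⁻¹)
    intermediate ⇌ isomer of the product (K = 2.10, k = 0.0370 min⁻¹, Ea = 77.0 kJ mol⁻¹, ΔH = −14.0 kJ mol⁻¹)
    crystals ⇌ released group, rate k4*(cs4 - [released group]) while solid is left; crystals form when [released group] > cs4 (solubility = 23.0 mM, k = 20.0 min⁻¹)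
    solid substrate ⇌ starting material, rate k5*(cs5 - [starting material]) while solid is left; crystals form when [starting material] > cs5 (solubility = 0.310 M, k = 0.640 min⁻¹)
    (constants at 20 °C)

The return of target to intermediate holds the intermediate up: with that return struck out, north-west ends at 0.295 % instead of 28.0 %. By the estimate, east has had 5.03 balance half-lives by the end, yet it still holds 11.5 % of starting material, with target at 1.86 times intermediate. For the repeat of east at −5 °C, the same line gives a balance half-life of 51.7 min, longer than the 10 min allowed, and that flask ends with 0.915 % of target beside 22.9 % of intermediate.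

(The readings were generated by integration with made-up constants; the scatter is artificial.)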